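The rate constants belong to no real substance.

Take the constants as a ratio first: the partner attacks starting material and mono adduct by the same kind of step, so at equal concentrations the mono adduct passes on to double product at a fraction s = 0.297 of the rate at which it is made, and this selectivity factor, the constant of the double-product step over that of the mono-adduct step, is what you carry.

    starting material + partner → mono adduct (k1 = 0.091 /M/min)
    starting material + mono adduct → side product (k2 = 0.0068 /M/min)
    2 partner → self-condensation product (k3 = 0.0017 /M/min)
    partner + mono adduct → double product (k4 = 0.027 /M/min)

the same everywhere: partner 0.825 M

|  | starting material | remark | time |
|---|---|---|---|
| autumn | 0.33 M | a single well-mixed tank run continuously and read at steady state, 2.5 h in it on average |  |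
| summer | 0.33 M | everything together in a closed stirred flask, run for 2.5 h | 2.5 h |
| dawn | 0.33 M (fed, over 2.00 h) | a stirred flask in which starting material is dosed at a steady rate over 2.00 h without added volume, worked up at 2.5 h | 2.5 h |
| spring | 0.33 M | a single well-mixed tank run continuously and read at steady state, 7.50 h in it on average |  |

- a species is counted by the starting material in it: one side product counts as two
- two of one species on the left: rate k times its square, two consumed each time
- the stated concentrations are those of everything mixed, before any reaction; amounts are the same in each set-up
- the feed brings no volume worth counting
- run time (summer): 2.5 h

* the set-up with the highest amount of mono adduct at the outlet or at the end, in percent of the starting material put in ("none" if the first two lie within 2 percentage points) (autumn / summer / dawn / spring / none)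
* amount of mono adduct at the outlet or at the end, in percent of the starting material put in, autumn
* amount of mono adduct at the outlet or at the end, in percent of the starting material put in, summer
* amount of mono adduct at the outlet or at the end, in percent of the starting material put in, dawn
* amount of mono adduct at the outlet or at the end, in percent of the starting material put in, spring

Ask first for the end state: 2.50 equivalents of partner stand against the two that full conversion to double product takes, so the mono adduct is a passing stage and the question is how far each vessel has gone when read. In the closed flask of summer the partner cancels when you divide the rates, and with x the fraction of starting material left, the mono adduct is (x^s − x)/(1 − s) of the charge, which peaks at 59.9% when x is 17.8%. But x = exp(−a), with a the constant times partner times time, and the partner falls. I take the geometric middle of its charge and its floor, B = 0.369 M, which gives a = 5.04, so x lies far past the peak and summer ends at 31.0%. You may object that self-condensation drains the partner, and the objection stands: at B it takes about 0.0694 M of partner over the run, which my floor does not count, so I carry a as a rough figure.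

A tank gives a/[(1 + a)(1 + sa)], so autumn, with the same a, reads 33.5%. In spring, a = 15.1 is suspect, since a longer stay uses more partner; the balance corrects B to 0.262 M, so a = 10.7 and spring gives 21.8%.

In dawn each portion of starting material follows the summer expression from its own moment of entry, so with the partner held at one mean value the mono adduct at the end is the average of that expression over the portions, whose a runs from c, for the last portion fed, to c + f, where f is the constant of the mono-adduct step times partner times the feed time and c the same for the time after the feed. For the partner I assume a straight fall and take the arithmetic middle of its charge and floor, B = 0.495 M, so f = 5.41, c = 1.35, and the average comes to 40.7%. My pick is dawn.

The forecast gave autumn 33%, summer 30.7%, dawn 40.5% and spring 22.5%, and chose dawn, holding that “Dosing the starting material delays adduct formation until much of the partner has gone”. The simulation gives autumn 33.0%, summer 31.0%, dawn 42.9% and spring 22.4%, with dawn highest.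

Once the feed is over, making of mono adduct stands to its passing on to double product as A/(sM), with A and M the starting material and mono adduct present. In dawn at 2.50 h, 10.2% of starting material and 42.9% of mono adduct make that ratio 0.801, below one, whereas the neighbour of dawn charged with 0.21 M of partner holds 51.4% and 36.2% at that time, a ratio of 4.78.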